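**Strategy**

The pyrrole ring (N1, C2–C5) is cut at the C3–C4 bond. C3 carries the tricosyl chain and C4 only hydrogen, so this bond can be the trisubstituted olefin of a 2,5-dihydropyrrole. Ring-closing metathesis of an N-allyl-N-tosyl α-amino ester, whose C3 is a 1,1-disubstituted alkene, forms that bond and the five-membered ring in one operation. The precursor, methyl 2-[allyl(tosyl)amino]-3-methylidenehexacosanoate, is assembled from a C22 bromide, 2,3-dibromopropene, a glyoxylate N-tosylimine and allyl bromide. After closure the ester is taken to the aldehyde level and the tosyl group leaves as sulfinate, which aromatises the ring to the target.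

Key step: step 5

Assumption: methyl glyoxylate is used as the freshly distilled monomer. Compounds 10, 12, 13, 14 and 15 are racemic at C2, which is acceptable because that carbon becomes the sp2 C2 of the pyrrole.

**Route**

Step 1
Reactants: 1 1-bromodocosane; 2 2,3-dibromopropene
Product: 4 2-bromopentacos-1-ene, via docosylmagnesium bromide 3 (not isolated)
Conditions: Mg, THF, 50 °C; then 2 (1.5 equiv), CuBr·SMe2 (5 mol %), THF, 0 °C → rt
Reagents that add atoms: magnesium, [Mg] (held only in intermediate 3)
Why: Copper-catalysed allylic substitution of a primary alkyl Grignard reagent on the allylic C–Br bond of 2 should give 4, since direct and allylically transposed attack lead to the same product and the vinylic C–Br bond is inert here.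

Step 2
Reactants: 5 methyl glyoxylate; 6 4-methylbenzenesulfonyl isocyanate
Product: 7 methyl (E)-2-[(4-methylbenzenesulfonyl)imino]acetate
Conditions: AlCl3 (1 mol %), toluene, 110 °C; volatiles removed, used crude
Reagents that add atoms: none
Why: Carbonyl–isocyanate metathesis (aza-Wittig-type [2+2] addition and cycloreversion with loss of CO2) is the standard entry to N-sulfonyl iminoacetates and touches only the aldehyde carbonyl.

Step 3
Reactants: 4 2-bromopentacos-1-ene; 7 methyl (E)-2-[(4-methylbenzenesulfonyl)imino]acetate
Product: 10 methyl 3-methylidene-2-[(4-methylbenzenesulfonyl)amino]hexacosanoate (racemic), via pentacos-1-en-2-ylmagnesium bromide 8 (not isolated), via pentacos-1-en-2-ylzinc chloride 9 (not isolated)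
Conditions: Mg (I2-activated), THF, 55 °C; ZnCl2 (1.05 equiv), THF, 0 °C; then 7 (1.3 equiv), toluene–THF, 0 °C → rt; 1 M HCl work-up
Reagents that add atoms: magnesium, [Mg] (in 8 only); zinc dichloride, Cl[Zn]Cl (in 9 only)
Why: 1,2-Addition of an alkenylzinc halide to a strongly electrophilic N-sulfonyl α-imino ester (organozinc Mannich-type addition, assisted by the magnesium halide from the transmetalation) should spare the ester and give the C2 stereocentre as a racemate, which is irrelevant because step 7 destroys it.

Step 4
Reactants: 10 methyl 3-methylidene-2-[(4-methylbenzenesulfonyl)amino]hexacosanoate; 11 allyl bromide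
Product: 12 methyl 3-methylidene-2-[(4-methylbenzenesulfonyl)(prop-2-en-1-yl)amino]hexacosanoate (racemic)
Conditions: K2CO3 (2 equiv), DMF–THF, rt
Reagents that add atoms: none
Why: SN2 N-alkylation of the sulfonamide anion with an allylic bromide should be clean, because the N–H is far more acidic than the C2–H and the mild carbonate leaves the β,γ-alkene in place.

Step 5
Reactants: 12 methyl 3-methylidene-2-[(4-methylbenzenesulfonyl)(prop-2-en-1-yl)amino]hexacosanoate
Product: 13 methyl 1-(4-methylbenzenesulfonyl)-3-tricosyl-2,5-dihydro-1H-pyrrole-2-carboxylate (racemic)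
Conditions: second-generation Grubbs catalyst RuCl2(=CHPh)(H2IMes)(PCy3) (5 mol %), CH2Cl2 (0.01 M), 40 °C
Reagents that add atoms: none
Why: The ruthenium benzylidene exchanges onto the unhindered N-allyl terminus, the resulting alkylidene adds across the tethered 1,1-disubstituted C3=CH2 alkene in a [2+2] step, and cycloreversion of the ruthenacyclobutane releases the ring olefin and a Ru=CH2 species that carries the chain, with ethene lost. The closest known reaction type is ring-closing metathesis of N-sulfonyl diallylamine derivatives to N-sulfonyl 3-pyrrolines, including cases that form trisubstituted ring olefins. The single ring closes as a five-membered 2,5-dihydropyrrole by joining the former allyl CH (C4) to C3, so the new double bond is endocyclic. No stereocentre is created, and the racemic one at C2 is untouched. The step needs ring closure to outrun intermolecular metathesis and double-bond migration: the 1,1-disubstituted alkene does not homodimerise, the N-sulfonyl group and the C2 ester favour the folded rotamer, high dilution disfavours dimerisation through the allyl group, and the non-basic sulfonamide nitrogen cannot bind ruthenium.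

Step 6
Reactants: 13 methyl 1-(4-methylbenzenesulfonyl)-3-tricosyl-2,5-dihydro-1H-pyrrole-2-carboxylate
Product: 14 [1-(4-methylbenzenesulfonyl)-3-tricosyl-2,5-dihydro-1H-pyrrol-2-yl]methanol (racemic)
Conditions: LiBH4 (2 equiv), THF, 0 °C → rt
Reagents that add atoms: none
Why: Chemoselective borohydride reduction of an α-heteroatom-activated methyl ester should give the primary alcohol, since the reagent is too weakly basic to trigger sulfinate loss and leaves the sulfonamide and ring olefin alone.

Step 7
Reactants: 14 [1-(4-methylbenzenesulfonyl)-3-tricosyl-2,5-dihydro-1H-pyrrol-2-yl]methanol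
Product: 17 3-tricosyl-1H-pyrrole-2-carbaldehyde, via N-tosyl pyrroline aldehyde 15 (not isolated), via 2H-pyrrole tautomer 16 (not isolated)
Conditions: SO3·pyridine (3 equiv), DMSO, iPr2NEt, CH2Cl2, 0 °C → rt; then DBU (3 equiv), rt
Reagents that add atoms: none
Why: Parikh–Doering oxidation should give the α-sulfonamido aldehyde, whose doubly activated C2–H is removed by DBU so that E1cB loss of p-toluenesulfinate from nitrogen and C5-to-N tautomerisation deliver the aromatic pyrrole, the known base-induced sulfinate elimination of N-sulfonyl 3-pyrrolines bearing a C2 acceptor.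

**Compound list**

1 | 1-bromodocosane | CCCCCCCCCCCCCCCCCCCCCCBr | starting material
2 | 2,3-dibromopropene | BrCC(Br)=C | starting material
3 | docosylmagnesium bromide | CCCCCCCCCCCCCCCCCCCCCC[Mg]Br | intermediate (not isolated)
4 | 2-bromopentacos-1-ene | CCCCCCCCCCCCCCCCCCCCCCCC(Br)=C | intermediate
5 | methyl glyoxylate | COC(=O)C=O | starting material
6 | 4-methylbenzenesulfonyl isocyanate | Cc1ccc(cc1)S(=O)(=O)N=C=O | starting material
7 | methyl (E)-2-[(4-methylbenzenesulfonyl)imino]acetate | COC(=O)/C=N/S(=O)(=O)c1ccc(C)cc1 | intermediate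
8 | pentacos-1-en-2-ylmagnesium bromide | CCCCCCCCCCCCCCCCCCCCCCCC(=C)[Mg]Br | intermediate (not isolated)
9 | pentacos-1-en-2-ylzinc chloride | CCCCCCCCCCCCCCCCCCCCCCCC(=C)[Zn]Cl | intermediate (not isolated)
10 | methyl 3-methylidene-2-[(4-methylbenzenesulfonyl)amino]hexacosanoate (racemic) | CCCCCCCCCCCCCCCCCCCCCCCC(=C)C(NS(=O)(=O)c1ccc(C)cc1)C(=O)OC | intermediate
11 | allyl bromide | C=CCBr | starting material
12 | methyl 3-methylidene-2-[(4-methylbenzenesulfonyl)(prop-2-en-1-yl)amino]hexacosanoate (racemic) | CCCCCCCCCCCCCCCCCCCCCCCC(=C)C(C(=O)OC)N(CC=C)S(=O)(=O)c1ccc(C)cc1 | intermediate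
13 | methyl 1-(4-methylbenzenesulfonyl)-3-tricosyl-2,5-dihydro-1H-pyrrole-2-carboxylate (racemic) | CCCCCCCCCCCCCCCCCCCCCCCC1=CCN(S(=O)(=O)c2ccc(C)cc2)C1C(=O)OC | intermediate
14 | [1-(4-methylbenzenesulfonyl)-3-tricosyl-2,5-dihydro-1H-pyrrol-2-yl]methanol (racemic) | CCCCCCCCCCCCCCCCCCCCCCCC1=CCN(S(=O)(=O)c2ccc(C)cc2)C1CO | intermediate
15 | 1-(4-methylbenzenesulfonyl)-3-tricosyl-2,5-dihydro-1H-pyrrole-2-carbaldehyde (racemic) | CCCCCCCCCCCCCCCCCCCCCCCC1=CCN(S(=O)(=O)c2ccc(C)cc2)C1C=O | intermediate (not isolated)
16 | 4-tricosyl-2H-pyrrole-5-carbaldehyde | CCCCCCCCCCCCCCCCCCCCCCCC1=CCN=C1C=O | intermediate (not isolated)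
17 | 3-tricosyl-1H-pyrrole-2-carbaldehyde | CCCCCCCCCCCCCCCCCCCCCCCc1cc[nH]c1C=O | target

**Step count and risks**

Total steps: 7. Longest linear sequence: 6 steps (1 → 4 → 10 → 12 → 13 → 14 → 17); imine 7 is made in one step on a side branch.

Steps most likely to fail:

1. Step 3. Magnesium insertion into the waxy alkenyl bromide may be sluggish, or the organometallic may attack the imine nitrogen or the ester instead of the imine carbon. The fallback is a Petasis borono-Mannich assembly that sets out from 4 and returns at 12, bypassing 10. Miyaura borylation of 4 (B2pin2, PdCl2(PPh3)2, PPh3, KOPh, toluene, 50 °C) should give 4,4,5,5-tetramethyl-2-(pentacos-1-en-2-yl)-1,3,2-dioxaborolane F1. Condensation of this boronate with glyoxylic acid monohydrate and allylamine (hexafluoroisopropanol–CH2Cl2, rt) should transfer the alkenyl group to the iminium carbon and give racemic 2-(allylamino)-3-methylidenehexacosanoic acid F2. Esterification (Me3SiCHN2, MeOH–toluene, rt) should give methyl 2-(allylamino)-3-methylidenehexacosanoate F3, and N-sulfonylation (TsCl, Et3N, DMAP, CH2Cl2) returns to 12.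

2. Step 5. Closure onto the 1,1-disubstituted alkene may be outrun by intermolecular metathesis at the allyl terminus or by ruthenium-hydride-induced double-bond migration. The fallback closes the same 2,5-dihydropyrrole at the N1–C5 bond by cyclisation of an α-amino allene; it sets out from 4 (with imine 7) and returns at 13. Dehydrobromination of 4 (LDA, THF, −20 °C → rt) should give pentacos-1-yne F4. Its lithium acetylide (n-BuLi, THF) is alkylated with (iodomethyl)trimethylsilane to trimethyl(hexacos-2-yn-1-yl)silane F5. BF3·OEt2-promoted SE2′ addition of this propargylsilane to 7 (CH2Cl2, −40 → 0 °C) should give racemic methyl 2-[(4-methylbenzenesulfonyl)amino]-3-tricosylpenta-3,4-dienoate F6. AgNO3 (10 mol %) in acetone should then close the ring by 5-endo attack of the sulfonamide nitrogen on the allene terminus to give 13.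

3. Step 7. The activated sulfoxide may attack the pyrrole as it forms, or the enolisable aldehyde may self-condense before the sulfinate leaves. The fallback aromatises at the ester oxidation level and adjusts the oxidation state afterwards; it sets out from 13 and returns at 17. DBU (CH2Cl2, rt) should eliminate p-toluenesulfinate from 13 to give methyl 3-tricosyl-1H-pyrrole-2-carboxylate F7. LiAlH4 (THF, 0 °C) should reduce it to (3-tricosyl-1H-pyrrol-2-yl)methanol F8, which is oxidised without delay with activated MnO2 (CH2Cl2, rt) to 17.

**Further compounds**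

F1 | step 3 | 4,4,5,5-tetramethyl-2-(pentacos-1-en-2-yl)-1,3,2-dioxaborolane | CCCCCCCCCCCCCCCCCCCCCCCC(=C)B1OC(C)(C)C(C)(C)O1
F2 | step 3 | 2-(allylamino)-3-methylidenehexacosanoic acid (racemic) | CCCCCCCCCCCCCCCCCCCCCCCC(=C)C(NCC=C)C(=O)O
F3 | step 3 | methyl 2-(allylamino)-3-methylidenehexacosanoate (racemic) | CCCCCCCCCCCCCCCCCCCCCCCC(=C)C(NCC=C)C(=O)OC
F4 | step 5 | pentacos-1-yne | CCCCCCCCCCCCCCCCCCCCCCCC#C
F5 | step 5 | trimethyl(hexacos-2-yn-1-yl)silane | CCCCCCCCCCCCCCCCCCCCCCCC#CC[Si](C)(C)C
F6 | step 5 | methyl 2-[(4-methylbenzenesulfonyl)amino]-3-tricosylpenta-3,4-dienoate (racemic) | CCCCCCCCCCCCCCCCCCCCCCCC(=C=C)C(NS(=O)(=O)c1ccc(C)cc1)C(=O)OC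
F7 | step 7 | methyl 3-tricosyl-1H-pyrrole-2-carboxylate | CCCCCCCCCCCCCCCCCCCCCCCc1cc[nH]c1C(=O)OC
F8 | step 7 | (3-tricosyl-1H-pyrrol-2-yl)methanol | CCCCCCCCCCCCCCCCCCCCCCCc1cc[nH]c1CO
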